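The easy step is a balance of gas. First product is an intermediate that disappears again, so this reckoning assumes two gas per substrate.

| setting | spring | flask |
|---|---|---|
| substrate | 0.20 M (fed, over 6.0 h) | 0.40 M (fed, over 6.0 h) |
| gas | 15 mM (held) | 15 mM (held) |
| remark | run made earlier |  |
| time |  | 15 d |

spring run (percent of the substrate charged)

| time / d | first product / % |
|---|---|
| 0.417 | 37.6 |
| 0.833 | 1.4 |
| 1.25 | 0 |
| 1.67 | 1.2 |
| 2.00 | 0 |
| 2.50 | 0 |
| 3.00 | 1.7 |

(scatter of a reading: 1 percentage point)

- time up to 15 d at which first product stands highest
- the amount of first product, in percent of the substrate charged, at that time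
- the first time at which first product reaches 19%, in the same percent

- at the start none of the gas is in solution

In the spring run, first product reads 37.6% at 0.417 d but 1.4% at 0.833 d. Two gas per substrate had therefore gone in by then, which puts the uptake s at no less than 0.480 M d⁻¹. The spring feed, at 0.800 M d⁻¹, outran that floor, and the flask's feed, at 1.60 M d⁻¹, outruns it further. So substrate should wait on gas, and the crossing of gas looks like the rate-limiting step.

Substrate and first product then both draw on gas, but the feed runs on the clock, so carrying a height from one flask to another is an assumption of this reckoning. On that assumption the height comes over from the spring run as a percentage: 37.6%, the peak share, the share of the charge standing as first product at its top. It is a reading with a scatter of 1 percentage point, and the next reading comes much later, so the true spring top may lie elsewhere.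

With uptake at the floor, this reckoning sets the flask's top near 0.833 d and its 19% near 0.158 d.

The forecast gave 0.48 d, 80% and 0.12 d, holding that “the chemistry looks saturated, near zero order”.

The flask gives 0.539 d, 37.4% and 0.205 d.

    gas ⇌ partner, rate k1*(csat - [partner]) (kL = 2.00 h⁻¹)
    substrate + partner → first product + released group (k = 120 M⁻¹ h⁻¹)
    partner + other mono adduct → double product + released group (k = 47.0 M⁻¹ h⁻¹)
    partner + first product → double product + released group (k = 43.0 M⁻¹ h⁻¹)
    substrate ⇌ dormant form (K = 1.00, k = 0.0820 h⁻¹)
    substrate + partner → other mono adduct + released group (k = 36.0 M⁻¹ h⁻¹)
    2 partner → self-condensation product (k = 0.960 M⁻¹ h⁻¹)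

The flask's top stands 0.20 points under the peak share, with released group at 0.349 M at 0.539 d, or 0.872 per substrate charged. The flask with 0.24 M of substrate takes the same reckoning: a peak share of 37.6% again, and 0.480 M of released group from two gas per substrate. That flask tops out at 38.6% and holds 0.480 M of released group at 15.0 d.

(The runs stem from a simulated flask with constants of no real substance.)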